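The numbers in the tables come from a simulation with made-up constants, and the scatter is random.

The ratio of target to the remainder of what the substrate became is what I carried through the red flask, the one asked about at 30 h.

in all of them: substrate 35 mM

|  | reagent | temperature | remark | time |
|---|---|---|---|---|
| red | 1.2 equiv | 0 °C | the very flask that is asked about, followed so far |  |
| grey | 2.4 equiv | 6 °C | run made earlier |  |
| flask | 1.20 equiv | 0 °C |  | 30 h |

| run | time / h | target / % | substrate / % |
|---|---|---|---|
| red | 3.00 | 40.1 | 0 |
| red | 8.00 | 40.2 | 0.4 |
| red | 15.0 | 40.9 | 1.1 |
| red | 25.0 | 41.2 | 0.2 |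
| grey | 0.250 | 28.6 | 2.1 |
| grey | 0.500 | 28.3 | 0 |
| grey | 1.33 | 31.2 | 0 |
| grey | 3.00 | 28.1 | 0 |

(scatter of a reading: 1 percentage point)

- target, in percent of the substrate first charged, at 30 h
- what to do for the largest gain in target; "none" if nothing gains more than 2 percentage points (Sunday's / Tuesday's / Monday's / Friday's / none)
- target present, with what was taken out counted in, in percent of the substrate first charged, after Tuesday's
- target present, with what was taken out counted in, in percent of the substrate first charged, after Friday's

- Sunday's: at 30 h take out 90% of the target then present, then wait 15 h
- Tuesday's: change nothing and wait 15 h more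
- Monday's: at 30 h raise the temperature by 25 K, then wait 15 h
- Friday's: at 30 h add reagent, 100% of the amount charged, then wait 15 h

- target taken out counts as made
- additions bring no volume worth counting

First I asked which inputs had to be known well. Time mattered little: in the red flask target rose by 1.1 percentage points between 3.00 h and 25.0 h, close to the scatter of 1 point. The red mean of 40.6% was good to about 0.5 points. Reagent and temperature together mattered strongly: the grey flask, with twice the reagent and at 6 °C, stood at 29.0%.

I took two paths to compete for the substrate, one using reagent and one not, and froze a product. The red ratio 0.684 times the charged 42.0 mM gives 28.7 mM, the split concentration, meaning the ratio times the charged c_reagent; it is a selectivity factor with the unit of a concentration. The grey flask gives 34.4 mM, higher, so one value did not serve both flasks, which also differ in temperature: the red value predicts 25.5% for grey, 3.6 points too low.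

Carrying the rise forward, I reckoned 41.5% at 30 h, and Tuesday's gain at 0.75 points, less than 2 points. If each part not turned into target took one reagent, c_reagent stood near 21.2 mM, so late substrate should go to the reagent path and to target in the ratio 0.739. With substrate reading 0.2% at 25.0 h, I chose none.

The forecast gave 40.7%, 40.8%, 40.7% and none, holding that “With no substrate left, extra reagent, heat or removing product has nothing to convert”.

The flask gives 42.5%, 43.5% after Tuesday's and 43.1% after Friday's, and the best option is Monday's, gaining 6.6 points, more than Tuesday's 0.96 points or Friday's 0.57 points.

    substrate → target (k = 0.0682 /min, Ea = 74.0 kJ/mol)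
    reagent + intermediate A ⇌ intermediate C (K = 15.0 /M, k = 0.0733 /M/min, Ea = 53.0 kJ/mol, ΔH = −30.0 kJ/mol)
    intermediate B ⇌ intermediate E (K = 2.10, k = 0.00480 /min, Ea = 94.0 kJ/mol, ΔH = −7.00 kJ/mol)
    intermediate B ⇌ intermediate D (K = 2.50, k = 1.40 /min, Ea = 67.0 kJ/mol, ΔH = 11.0 kJ/mol)
    substrate + reagent → intermediate A (k = 2.42 /M/min, Ea = 50.0 kJ/mol)
    substrate ⇌ intermediate B (K = 14.5, k = 0.0239 /min, Ea = 90.0 kJ/mol, ΔH = −29.0 kJ/mol)
    (constants at 0 °C)

At 30.0 h the flask holds 8.70% as intermediate B, intermediate D and intermediate E, and its substrate, at 0.0173%, goes to intermediate A at 0.74 of its rate to target, where my ratio stood at 0.739. For the neighbour flask with 0.480 equiv of reagent, the split concentration gives 63.1% of target, and that flask holds 61.7%.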